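## Structural features

The target is a labdane: a trans-fused decalin (ring A = C1–C5 and C10, ring B = C5–C10) that carries on C9 a two-carbon link (C11–C12) to the α-carbon C13 of a butenolide (C13=C14, C15 methylene, ring oxygen, C16 carbonyl). Five stereocentres form one unbroken chain C4–C5–C10–C9–C8. C4 and C10 are quaternary: C4 bears the C18 methyl (α) and the axial C19 carboxyl (β), C10 bears the C20 methyl (β), so carboxyl and methyl are syn-diaxial. H5 and H9 are α, and the C17 hydroxymethyl on C8 is α and equatorial, trans to the side chain. The fragile groups are the butenolide (reducible, sensitive to base and nucleophiles), the primary alcohol, and the neopentyl axial acid, which cannot be freed by saponification once the butenolide is present. The real difficulty is the pair of quaternary centres C4 and C10, held 1,3 across C5 with defined relative configuration, together with the trans ring fusion. The key step exploits the fact that C10 carries a methyl group and lies para to C7 within ring B: ring B can start as a p-cresol with its oxygen on C7, and its para carbon becomes the quaternary C10 when ring A closes onto it. The C7 oxygen later makes C8 nucleophilic for the introduction of C17 and is then removed.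

## Logic of the disconnections

33 ⇒ 32. The O–tert-butyl bond of the C19 ester and the O–CH2 bond of the C17 acetal are cut together. Both are acid-labile, so the hindered axial acid and the alcohol are released in one step without a nucleophile at the acyl carbon. The forward step must be an acidolysis that leaves the butenolide untouched.

32 ⇒ 29 + 30. The sp3–sp2 bond C12–C13 is cut. The unsaturated lactone, the most fragile part, then arrives intact as 30 in the last C–C bond formation, and the side chain shrinks to a two-carbon iodide. The forward step needs a C12 nucleophile (31) that tolerates ester, acetal and the electrophilic lactone, and it must run without base.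

29 ⇒ 28 ⇒ 27. The C12–I bond is traced back to C12–O and then to the O–Si bond. Oxygen on C12 is what the arene synthesis delivers. The demand is orthogonality: the C12 silyl ether must fall while the C17 acetal stays.

27 ⇒ 24 ⇒ 23. The C7 methylene is taken back to a carbonyl (through 25 and 26) and the C17 acetal to the free alcohol. The C7 carbonyl is kept because it is the former phenol oxygen and the only handle that makes C8 nucleophilic. The forward deoxygenation must not pass through a C7 carbanion or enolisable intermediate that would eliminate or epimerise at C8.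

23 ⇒ 21. The C8–C17 bond is cut: a one-carbon electrophile adds to the C8 enolate 22. One stereocentre disappears. The forward step demands enolisation toward C8 and not C6, and attack on the α-face.

21 ⇒ 20. The hydrogens on C5, C6, C8 and C9 are removed to give the C5=C6 and C8=C9 double bonds. Two stereocentres vanish and the cross-conjugated dienone appears. The forward hydrogenation must deliver hydrogen to the α-face at both β-carbons.

20 ⇒ 17. The C2 methylene is taken back to a carbonyl (through 18 and 19). This carbonyl is the residue of the carbon nucleophile of the key step. It is removed at the dienone stage because only there do the C2 and C7 carbonyls differ in kind; a saturated 2,7-diketone could not be enolised selectively at C8. The forward step must reduce a saturated ketone and ignore a dienone.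

17 ⇒ 16. The C1–C10 bond is cut (key step). Ring A opens and ring B becomes an arene, so a bicycle with two stereocentres becomes a benzene with one (C4). The forward step demands oxidative C–C bond formation at the para carbon, relay of configuration from C4 to C10, and survival of the enol ether until it reacts.

16 ⇒ 13. The O–Si bond of the enol ether is cut back to the methyl ketone. The forward step needs kinetic enolisation at the methyl carbon C1 and a free phenol beside an intact enol ether (through 14 and 15).

13 ⇒ 12 ⇒ 11. The phenol is masked as a benzyl ether and the C19 acid is unmasked. The benzyl ether carries the phenol through organometallic and basic steps. The forward esterification must succeed at a hindered acid without acyl substitution.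

11 ⇒ 10. The C1–C2 bond is cut: a methyl nucleophile opens a cyclic anhydride. The two acid-level carbons are told apart by hindrance alone. The forward step demands a single addition at the carbonyl remote from C4.

10 ⇒ 9 ⇒ 7. The anhydride is opened to the diacid, and C2 is taken back to the alcohol level held in the lactone (through 8). The lactone is the product of the asymmetric arylation. The forward oxidation must outrun relactonisation.

7 ⇒ 5 + 6. The aryl–C4 bond is cut: catalytic asymmetric α-arylation of a lactone enolate. This sets the only stereocentre of 16 and leads to a simple aryl bromide and a commercial lactone. The demand is enantiofacial control at a coupling site flanked by an ortho methyl group.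

5 ⇒ 4 ⇒ 2. The O–Si bond and then the aryl–C11 bond are cut: the aryl anion 3 opens a two-carbon epoxide. This leads to a symmetrical dibromide. The forward step demands clean mono-metalation.

2 ⇒ 1. The benzyl–oxygen bond is cut to reach the commercial phenol.

## Other disconnections considered

Alternative 1: The cut is through C5–C10 and C8–C9, which opens both rings to the acyclic enal–vinylallene A2: an (E)-enal (C9=C10 with the C11 aldehyde) tethered through C1–C3 and the quaternary C4 to the vinylallene C5=C6–C7=C8=C17. The forward key step is an intramolecular Diels–Alder reaction promoted by Me2AlCl A3, giving the octalin aldehyde A1.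
- In its favour: two rings, two C–C bonds and three stereocentres (C5, C9, C10) would arise in one step. C17 is already in place as an exocyclic methylene and C11 as an aldehyde. No oxygen has to be removed from C2 or C7. On bonds formed per step and on redox economy this plan is better than the chosen one.
- Against it: the only resident stereocentre, C4, sits on the tether and must discriminate methyl from ester in the folded transition state. This is the same kind of 1,3-relay as in the chosen plan, so the two are equal on that point. A β,β-disubstituted enal that must form a quaternary carbon is a poor dienophile, and the strong Lewis acid it needs endangers the vinylallene (isomerisation, [2+2] addition) and the tert-butyl ester. The trans fusion requires one specific folding.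
- Precursor and aftermath: A2 combines a stereodefined trisubstituted enal, a vinylallene and an acyclic quaternary stereocentre, and is harder to make than 16. After the cycloaddition, A1 still needs selective saturation of C6=C7 beside the diene, conversion of C8=C17 into an equatorial hydroxymethyl (hydroboration from the open α-face would put C17 axial), and a multi-carbon extension at C11.
- Comparison: more elegant in skeletal terms, less secure mechanistically, and not clearly shorter overall.

Alternative 2: The cut is through C8–C9 of ring B, with a temporary C12–C17 bond, leading to the ring A enyne A5 (alkyne C9≡C11 on C10, butenyl chain ending in C8=C17 on C5). The forward key step is a Pauson–Khand reaction of the Co2(CO)8 A6 complex of A5, which closes ring B and a cyclopentenone to give the tricyclic enone A4.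
- In its favour: intramolecular Pauson–Khand reactions of enynes of this length are dependable, and the quaternary propargylic C10 helps the closure. As a reaction type the key step is at least the equal of the phenol dearomatisation, and probably the more reliable. It brings in C12 and fixes C17 in one operation, where the chosen route needs two separate C–C bond formations. It needs no deoxygenation at C2 or C7.
- Against it: the step begins after the hard part. A5 already contains C4, C5 and C10, including both quaternary centres, so the problem that the dearomatisation solves is left to an unspecified ring A synthesis. C9 stays trigonal and must be set later by conjugate reduction. The cyclopentenone is sacrificial: the C12–C17 bond must be cut again with C17 and C12 told apart, for example by a Baeyer–Villiger oxidation of a ketone flanked by two methylene groups, where migratory preference is not secured. The C1=C2 alkene and stoichiometric A6 are further costs.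
- Comparison: the ring dismantling costs about what the two deoxygenations of the chosen route cost, while the front end is longer and less defined.

Alternative 3: The cut is through C4–C5 and C2–C3 of ring A, leading to the diene A8 ((E)-configured, C5=C10–C1=C2, carrying the C6–C8 chain with the C8 stereocentre, its silyloxymethyl group and a vinyl group) and 2-methylacrolein A9. The forward key step is a Diels–Alder reaction under a chiral cationic oxazaborolidine Lewis acid, giving the cyclohexenecarbaldehyde A7.
- In its favour: the C4 quaternary centre and C5 are set by a catalyst from a trivial dienophile, and the aldehyde is C19 at a convenient oxidation level. On the C4 problem this is the equal or the better of the nickel arylation of the chosen route, which must cope with an ortho substituent. No aromatic detour and no superfluous oxygen are involved.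
- Against it: ring B and the quaternary C10 are not made. A7 holds only a C10=C1 alkene and a vinyl group, so a later C9–C10 ring closure must create the second quaternary centre and C9 with control; the hardest bond is postponed. The directing effects of the terminal alkyl group and the internal methyl group of A8 oppose each other, so regiochemistry is not assured. The new bond joins a quaternary to a tertiary carbon. A8 needs its own asymmetric synthesis for C8.
- Comparison: better on ring A and C4, silent on C10. The chosen plan fixes C10 in the key step and leaves C5 and C9 to a hydrogenation. Overall step counts should be similar, with the larger unknown in the later ring B closure.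

Key step: step 11

Remark: atoms are numbered as in labdanes (C1–C20); α is the face opposite the C20 methyl group; TBS = tert-butyldimethylsilyl, MOM = methoxymethyl, Ts = 4-methylphenylsulfonyl.
Remark: (S)-BINAP is assumed to give the (S)-lactone 7; if the sense of induction is the opposite, (R)-BINAP is used in step 4 and nothing else changes.
Remark: 1, 6 and 30 are taken as catalogue compounds; 6 is used as the racemate because its stereocentre is erased on enolisation.
Remark: the C=N geometry of 18 and 25 and the configuration at the reduced carbon of 19 and 26 are not controlled and are of no consequence.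

## Route

Step 1
Reactants: 1 3,5-dibromo-4-methylphenol
Product: 2 5-(benzyloxy)-1,3-dibromo-2-methylbenzene
Conditions: BnBr, K2CO3, DMF, rt
Reagents that add atoms: benzyl bromide, BrCc1ccccc1
Why: Williamson etherification of the phenoxide; the benzyl ether survives the organolithium, amide-base and Grignard steps and is later removed by hydrogenolysis without touching silyl ethers or the tert-butyl ester.

Step 2
Reactants: 2 5-(benzyloxy)-1,3-dibromo-2-methylbenzene
Product: 4 2-[5-(benzyloxy)-3-bromo-2-methylphenyl]ethan-1-ol, via aryllithium 3 (not isolated)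
Conditions: n-BuLi (1.0 equiv), THF, −78 °C; ethylene oxide, BF3·OEt2, −78 °C; H2O
Reagents that add atoms: ethylene oxide, C1CO1
Why: Bromine–lithium exchange on a dibromide with two equivalent bromines stops at the mono-lithio stage with one equivalent of base, which avoids a statistical mono-coupling. Lewis-acid-assisted epoxide opening by the aryllithium attaches C11 and C12 with the oxygen handle on C12.

Step 3
Reactants: 4 2-[5-(benzyloxy)-3-bromo-2-methylphenyl]ethan-1-ol
Product: 5 {2-[5-(benzyloxy)-3-bromo-2-methylphenyl]ethoxy}(tert-butyl)dimethylsilane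
Conditions: TBSCl, imidazole, DMF, rt
Reagents that add atoms: tert-butyldimethylsilyl chloride, CC(C)(C)[Si](C)(C)Cl
Why: Standard silylation of a primary alcohol; the TBS ether is stable to the bases, the Grignard reagent and the hydrogenations that follow and is cleaved selectively by fluoride in step 17.

Step 4
Reactants: 5 {2-[5-(benzyloxy)-3-bromo-2-methylphenyl]ethoxy}(tert-butyl)dimethylsilane; 6 α-methyl-γ-butyrolactone (racemic)
Product: 7 (S)-3-{5-(benzyloxy)-2-methyl-3-[2-(TBSO)ethyl]phenyl}-3-methyldihydrofuran-2(3H)-one
Conditions: Ni(cod)2 (cat.), (S)-BINAP (cat.), NaHMDS, ZnBr2 (cat.), toluene/THF, 60 °C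
Reagents that add atoms: none
Why: Nickel/BINAP-catalysed enantioselective α-arylation of an α-substituted γ-butyrolactone enolate: oxidative addition of the aryl bromide to zerovalent nickel, transmetalation with the sodium enolate and reductive elimination form the C4–C5 bond. The chiral diphosphine differentiates the two faces of the planar enolate and sets the quaternary C4 as (S). The ortho methyl group makes this the most demanding coupling of the front end.

Step 5
Reactants: 7 (S)-3-{5-(benzyloxy)-2-methyl-3-[2-(TBSO)ethyl]phenyl}-3-methyldihydrofuran-2(3H)-one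
Product: 9 (S)-2-{5-(benzyloxy)-2-methyl-3-[2-(TBSO)ethyl]phenyl}-2-methylbutanedioic acid, via lithium hydroxy carboxylate 8 (not isolated)
Conditions: LiOH, THF/H2O, 40 °C; then TEMPO (cat.), NaClO2, NaOCl (cat.), MeCN/phosphate buffer (pH 6.7), 35 °C; aq. HCl to pH 3
Reagents that add atoms: lithium hydroxide, [Li+].[OH-]; sodium chlorite, [Na+].[O-]Cl=O
Why: Saponification exposes the C2 alcohol as the carboxylate salt, which cannot relactonise. The TEMPO/chlorite oxidation then takes the primary alcohol to the acid near neutral pH with only catalytic hypochlorite, which spares the electron-rich arene. C4 is quaternary and cannot epimerise.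

Step 6
Reactants: 9 (S)-2-{5-(benzyloxy)-2-methyl-3-[2-(TBSO)ethyl]phenyl}-2-methylbutanedioic acid
Product: 10 (S)-3-{5-(benzyloxy)-2-methyl-3-[2-(TBSO)ethyl]phenyl}-3-methyldihydrofuran-2,5-dione
Conditions: Ac2O, 60 °C
Reagents that add atoms: none
Why: Cyclodehydration of a succinic acid to its five-membered anhydride, helped by the geminal substitution at C4.

Step 7
Reactants: 10 (S)-3-{5-(benzyloxy)-2-methyl-3-[2-(TBSO)ethyl]phenyl}-3-methyldihydrofuran-2,5-dione
Product: 11 (S)-2-{5-(benzyloxy)-2-methyl-3-[2-(TBSO)ethyl]phenyl}-2-methyl-4-oxopentanoic acid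
Conditions: MeMgBr (1.05 equiv), THF, −78 °C; aq. HCl
Reagents that add atoms: methylmagnesium bromide, C[Mg]Br
Why: Grignard addition to an unsymmetrical succinic anhydride takes place at the carbonyl remote from the quaternary carbon and forms the C1–C2 bond. Ring opening gives the magnesium carboxylate of the γ-keto acid, and one equivalent at low temperature limits a second addition.

Step 8
Reactants: 11 (S)-2-{5-(benzyloxy)-2-methyl-3-[2-(TBSO)ethyl]phenyl}-2-methyl-4-oxopentanoic acid
Product: 12 tert-butyl (S)-2-{5-(benzyloxy)-2-methyl-3-[2-(TBSO)ethyl]phenyl}-2-methyl-4-oxopentanoate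
Conditions: t-BuOC(=NH)CCl3, cyclohexane/CH2Cl2, rt
Reagents that add atoms: tert-butyl 2,2,2-trichloroacetimidate, CC(C)(C)OC(=N)C(Cl)(Cl)Cl
Why: Imidate tert-butylation alkylates the carboxyl oxygen, so the hindrance at the acyl carbon does not matter. The resulting ester has no α-hydrogen and is later cleaved by acid alone.

Step 9
Reactants: 12 tert-butyl (S)-2-{5-(benzyloxy)-2-methyl-3-[2-(TBSO)ethyl]phenyl}-2-methyl-4-oxopentanoate
Product: 13 tert-butyl (S)-2-{5-hydroxy-2-methyl-3-[2-(TBSO)ethyl]phenyl}-2-methyl-4-oxopentanoate
Conditions: H2 (1 atm), Pd/C, EtOAc, rt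
Reagents that add atoms: none
Why: Hydrogenolysis of the aryl benzyl ether; ketone, silyl ether and tert-butyl ester are inert under these conditions.

Step 10
Reactants: 13 tert-butyl (S)-2-{5-hydroxy-2-methyl-3-[2-(TBSO)ethyl]phenyl}-2-methyl-4-oxopentanoate
Product: 16 tert-butyl (S)-4-(TBSO)-2-{5-hydroxy-2-methyl-3-[2-(TBSO)ethyl]phenyl}-2-methylpent-4-enoate, via dilithium phenoxide enolate 14 (not isolated), via tris-silyl compound 15 (not isolated)
Conditions: LDA (2.3 equiv), THF, −78 °C; TBSOTf (2.4 equiv), −78 °C; then Cs2CO3, DMF/H2O, rt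
Reagents that add atoms: tert-butyldimethylsilyl trifluoromethanesulfonate, CC(C)(C)[Si](C)(C)OS(=O)(=O)C(F)(F)F
Why: Kinetic enolate silylation: after the phenoxide forms, LDA removes a proton from the methyl carbon C1, since the C3 methylene is shielded by the quaternary C4. Carbonate then cleaves only the aryl silyl ether, because phenoxide is a far better leaving group than an enolate or alkoxide. A TBS enol ether is chosen over a trimethylsilyl one so that it survives this unmasking and the acidic medium of step 11.

Step 11
Reactants: 16 tert-butyl (S)-4-(TBSO)-2-{5-hydroxy-2-methyl-3-[2-(TBSO)ethyl]phenyl}-2-methylpent-4-enoate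
Product: 17 tert-butyl (1S,4aR)-1,4a-dimethyl-3,7-dioxo-5-[2-(TBSO)ethyl]-1,2,3,4,4a,7-hexahydronaphthalene-1-carboxylate
Conditions: PhI(OAc)2, (CF3)2CHOH/CH2Cl2, −20 °C
Reagents that add atoms: none
Why: Ligand exchange of the phenol at trivalent iodine gives an aryloxy-λ3-iodane, which ionises in the fluorinated alcohol (loss of iodobenzene and acetate) to a phenoxonium-type cation whose charge is concentrated on C10, the para carbon that bears the methyl group and is flanked by two alkylated ring carbons. C1 of the silyl enol ether adds to C10, and the silyloxocarbenium ion gives up its silyl group to acetate, leaving the C2 ketone and the cross-conjugated C7 dienone. The closest known reaction type is the hypervalent-iodine dearomatisation of para-alkylphenols by π-carbon nucleophiles (silyl enol ethers, allylsilanes, enamides) to 4,4-disubstituted cyclohexadienones; the usual spiro mode is replaced by a fused one because the tether starts at the meta carbon C5. Ring A closes in a six-membered enol-endo mode in which C1, C2, C5 and C10 all become ring atoms. The one new stereocentre, C10, is controlled by C4 through a chair-like transition state: C3 leaves the arene plane on the face of attack, the C18 methyl lies in the plane next to H6 and the ester takes the pseudo-axial site, because an axial C4 methyl would meet the emerging C20 methyl in a methyl/methyl syn-diaxial contact that is worse than the ester/methyl one. The step needs attack at C10 and not at the unsubstituted ortho carbon C6 (which would rearomatise to a tetralone), and oxidation of the phenol before the enol ether. Charge localisation at the alkylated para carbon, fast ligand exchange of phenols at iodine and the bulk of the TBS enol ether should secure this. The para methyl cannot be lost, so the dienone cannot return to an arene, and C5, C8 and C9 stay trigonal for later reduction.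

Step 12
Reactants: 17 tert-butyl (1S,4aR)-1,4a-dimethyl-3,7-dioxo-5-[2-(TBSO)ethyl]-1,2,3,4,4a,7-hexahydronaphthalene-1-carboxylate
Product: 20 tert-butyl (1S,4aR)-1,4a-dimethyl-7-oxo-5-[2-(TBSO)ethyl]-1,2,3,4,4a,7-hexahydronaphthalene-1-carboxylate, via C2 tosylhydrazone 18 (not isolated), via C2 borylated tosylhydrazine 19 (not isolated)
Conditions: TsNHNH2, EtOH, 50 °C; evaporate; catecholborane, CHCl3, 0 °C; NaOAc·3H2O, 60 °C
Reagents that add atoms: none
Why: Only the saturated C2 ketone condenses with the sulfonylhydrazide; the doubly vinylogous dienone carbonyl is too poor an electrophile. Kabalka-type reduction of the tosylhydrazone by catecholborane, then acetate-induced loss of sulfinate and nitrogen, gives the methylene. Catecholborane does not reduce the s-trans dienone, and the fully substituted β-carbons rule out conjugate addition.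

Step 13
Reactants: 20 tert-butyl (1S,4aR)-1,4a-dimethyl-7-oxo-5-[2-(TBSO)ethyl]-1,2,3,4,4a,7-hexahydronaphthalene-1-carboxylate
Product: 21 tert-butyl (1S,4aR,5S,8aR)-1,4a-dimethyl-7-oxo-5-[2-(TBSO)ethyl]decahydronaphthalene-1-carboxylate
Conditions: H2 (3 atm), Pd/C, EtOAc, rt
Reagents that add atoms: none
Why: Heterogeneous syn-hydrogenation of both enone double bonds from the α-face: the β-face of C5 is closed by the syn-diaxial C19 ester and C20 methyl, and that of C9 by the adjacent axial C20 methyl. This should give H5α (trans fusion) and H9α with the side chain equatorial.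

Step 14
Reactants: 21 tert-butyl (1S,4aR,5S,8aR)-1,4a-dimethyl-7-oxo-5-[2-(TBSO)ethyl]decahydronaphthalene-1-carboxylate
Product: 23 tert-butyl (1S,4aR,5S,6R,8aR)-6-(hydroxymethyl)-1,4a-dimethyl-7-oxo-5-[2-(TBSO)ethyl]decahydronaphthalene-1-carboxylate, via lithium enolate 22 (not isolated)
Conditions: LDA, THF, −78 °C; HCHO (gas), −78 °C; H2O
Reagents that add atoms: formaldehyde, C=O
Why: Kinetic deprotonation is expected at C8, because the C6 hydrogens are screened by C5 with its two quaternary neighbours and by the C18 methyl; this is also the usual direction of enolisation of trans-fused ketones of this type, away from the ring fusion. Aldol addition to monomeric formaldehyde occurs anti to the axial C20 methyl, placing C17 α and equatorial, trans to the C9 chain. That epimer is also the thermodynamic one.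

Step 15
Reactants: 23 tert-butyl (1S,4aR,5S,6R,8aR)-6-(hydroxymethyl)-1,4a-dimethyl-7-oxo-5-[2-(TBSO)ethyl]decahydronaphthalene-1-carboxylate
Product: 24 tert-butyl (1S,4aR,5S,6R,8aR)-6-[(methoxymethoxy)methyl]-1,4a-dimethyl-7-oxo-5-[2-(TBSO)ethyl]decahydronaphthalene-1-carboxylate
Conditions: MOMCl, i-Pr2NEt, CH2Cl2, 0 °C to rt
Reagents that add atoms: chloromethyl methyl ether, COCCl
Why: Acetal protection of the primary alcohol under mildly basic conditions blocks retro-aldol cleavage. The MOM ether withstands fluoride, iodination and organozinc chemistry and falls with the tert-butyl ester in the final acid step.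

Step 16
Reactants: 24 tert-butyl (1S,4aR,5S,6R,8aR)-6-[(methoxymethoxy)methyl]-1,4a-dimethyl-7-oxo-5-[2-(TBSO)ethyl]decahydronaphthalene-1-carboxylate
Product: 27 tert-butyl (1S,4aR,5S,6R,8aR)-6-[(methoxymethoxy)methyl]-1,4a-dimethyl-5-[2-(TBSO)ethyl]decahydronaphthalene-1-carboxylate, via C7 tosylhydrazone 25 (not isolated), via C7 borylated tosylhydrazine 26 (not isolated)
Conditions: TsNHNH2, EtOH, 60 °C; evaporate; catecholborane, CHCl3, 0 °C; NaOAc·3H2O, 60 °C
Reagents that add atoms: none
Why: The same Kabalka-type tosylhydrazone reduction as in step 12 removes the C7 oxygen under near-neutral conditions, without a C7 carbanion that could expel the C17 oxygen. C8 already holds its thermodynamic equatorial configuration and is fixed once the carbonyl is gone.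

Step 17
Reactants: 27 tert-butyl (1S,4aR,5S,6R,8aR)-6-[(methoxymethoxy)methyl]-1,4a-dimethyl-5-[2-(TBSO)ethyl]decahydronaphthalene-1-carboxylate
Product: 28 tert-butyl (1S,4aR,5S,6R,8aR)-5-(2-hydroxyethyl)-6-[(methoxymethoxy)methyl]-1,4a-dimethyldecahydronaphthalene-1-carboxylate
Conditions: TBAF, THF, 0 °C to rt
Reagents that add atoms: none
Why: Fluoride-induced desilylation frees only the C12 alcohol; the acetal and the tert-butyl ester are inert to fluoride.

Step 18
Reactants: 28 tert-butyl (1S,4aR,5S,6R,8aR)-5-(2-hydroxyethyl)-6-[(methoxymethoxy)methyl]-1,4a-dimethyldecahydronaphthalene-1-carboxylate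
Product: 29 tert-butyl (1S,4aR,5S,6R,8aR)-5-(2-iodoethyl)-6-[(methoxymethoxy)methyl]-1,4a-dimethyldecahydronaphthalene-1-carboxylate
Conditions: I2, PPh3, imidazole, CH2Cl2, 0 °C to rt
Reagents that add atoms: iodine, [I][I]
Why: Appel-type iodination of a primary alcohol through the alkoxyphosphonium salt and SN2 displacement; imidazole buffers the medium so the acetal and the ester are not exposed to acid.

Step 19
Reactants: 29 tert-butyl (1S,4aR,5S,6R,8aR)-5-(2-iodoethyl)-6-[(methoxymethoxy)methyl]-1,4a-dimethyldecahydronaphthalene-1-carboxylate; 30 3-bromo-2(5H)-furanone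
Product: 32 tert-butyl (1S,4aR,5S,6R,8aR)-6-[(methoxymethoxy)methyl]-1,4a-dimethyl-5-[2-(2-oxo-2,5-dihydrofuran-3-yl)ethyl]decahydronaphthalene-1-carboxylate, via alkylzinc iodide 31 (not isolated)
Conditions: Zn, LiCl, THF, 40 °C; then 30, Pd(OAc)2 (cat.), SPhos (cat.), THF, rt
Reagents that add atoms: none
Why: Direct zinc insertion into the primary C–I bond gives an alkylzinc iodide that tolerates ester and acetal. Negishi coupling with the electron-poor alkenyl bromide forms C12–C13 and delivers the α-substituted butenolide in one piece, without base that could deprotonate the lactone at C15.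

Step 20
Reactants: 32 tert-butyl (1S,4aR,5S,6R,8aR)-6-[(methoxymethoxy)methyl]-1,4a-dimethyl-5-[2-(2-oxo-2,5-dihydrofuran-3-yl)ethyl]decahydronaphthalene-1-carboxylate
Product: 33 (1S,4aR,5S,6R,8aR)-6-(hydroxymethyl)-1,4a-dimethyl-5-[2-(2-oxo-2,5-dihydrofuran-3-yl)ethyl]decahydronaphthalene-1-carboxylic acid
Conditions: CF3CO2H, CH2Cl2, H2O, 0 °C to rt; then aq. NaHCO3
Reagents that add atoms: none
Why: Acidolysis removes the tert-butyl group as isobutene and hydrolyses the MOM acetal in the same operation, so the hindered axial acid is freed without attack at its acyl carbon. The butenolide is stable to acid, and the mild basic work-up cleaves any trifluoroacetate formed on C17.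

## Compound list

1 | 3,5-dibromo-4-methylphenol | Cc1c(Br)cc(O)cc1Br | starting material
2 | 5-(benzyloxy)-1,3-dibromo-2-methylbenzene | Cc1c(Br)cc(OCc2ccccc2)cc1Br | intermediate
3 | [5-(benzyloxy)-3-bromo-2-methylphenyl]lithium | Cc1c([Li])cc(OCc2ccccc2)cc1Br | intermediate
4 | 2-[5-(benzyloxy)-3-bromo-2-methylphenyl]ethan-1-ol | Cc1c(Br)cc(OCc2ccccc2)cc1CCO | intermediate
5 | {2-[5-(benzyloxy)-3-bromo-2-methylphenyl]ethoxy}(tert-butyl)dimethylsilane | Cc1c(Br)cc(OCc2ccccc2)cc1CCO[Si](C)(C)C(C)(C)C | intermediate
6 | α-methyl-γ-butyrolactone (racemic 3-methyldihydrofuran-2(3H)-one) | CC1CCOC1=O | starting material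
7 | (S)-3-{5-(benzyloxy)-2-methyl-3-[2-(TBSO)ethyl]phenyl}-3-methyldihydrofuran-2(3H)-one | C[C@]1(CCOC1=O)c1cc(OCc2ccccc2)cc(CCO[Si](C)(C)C(C)(C)C)c1C | intermediate
8 | lithium (S)-2-{5-(benzyloxy)-2-methyl-3-[2-(TBSO)ethyl]phenyl}-4-hydroxy-2-methylbutanoate | OCC[C@](C)(C(=O)[O-])c1cc(OCc2ccccc2)cc(CCO[Si](C)(C)C(C)(C)C)c1C.[Li+] | intermediate
9 | (S)-2-{5-(benzyloxy)-2-methyl-3-[2-(TBSO)ethyl]phenyl}-2-methylbutanedioic acid | OC(=O)C[C@](C)(C(=O)O)c1cc(OCc2ccccc2)cc(CCO[Si](C)(C)C(C)(C)C)c1C | intermediate
10 | (S)-3-{5-(benzyloxy)-2-methyl-3-[2-(TBSO)ethyl]phenyl}-3-methyldihydrofuran-2,5-dione | O=C1C[C@](C)(C(=O)O1)c1cc(OCc2ccccc2)cc(CCO[Si](C)(C)C(C)(C)C)c1C | intermediate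
11 | (S)-2-{5-(benzyloxy)-2-methyl-3-[2-(TBSO)ethyl]phenyl}-2-methyl-4-oxopentanoic acid | CC(=O)C[C@](C)(C(=O)O)c1cc(OCc2ccccc2)cc(CCO[Si](C)(C)C(C)(C)C)c1C | intermediate
12 | tert-butyl (S)-2-{5-(benzyloxy)-2-methyl-3-[2-(TBSO)ethyl]phenyl}-2-methyl-4-oxopentanoate | CC(=O)C[C@](C)(C(=O)OC(C)(C)C)c1cc(OCc2ccccc2)cc(CCO[Si](C)(C)C(C)(C)C)c1C | intermediate
13 | tert-butyl (S)-2-{5-hydroxy-2-methyl-3-[2-(TBSO)ethyl]phenyl}-2-methyl-4-oxopentanoate | CC(=O)C[C@](C)(C(=O)OC(C)(C)C)c1cc(O)cc(CCO[Si](C)(C)C(C)(C)C)c1C | intermediate
14 | dilithium salt of 13 (phenoxide and C1 enolate) | C=C(O[Li])C[C@](C)(C(=O)OC(C)(C)C)c1cc(O[Li])cc(CCO[Si](C)(C)C(C)(C)C)c1C | intermediate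
15 | tert-butyl (S)-4-(TBSO)-2-{2-methyl-5-(TBSO)-3-[2-(TBSO)ethyl]phenyl}-2-methylpent-4-enoate | C=C(O[Si](C)(C)C(C)(C)C)C[C@](C)(C(=O)OC(C)(C)C)c1cc(O[Si](C)(C)C(C)(C)C)cc(CCO[Si](C)(C)C(C)(C)C)c1C | intermediate
16 | tert-butyl (S)-4-(TBSO)-2-{5-hydroxy-2-methyl-3-[2-(TBSO)ethyl]phenyl}-2-methylpent-4-enoate (key-step precursor) | C=C(O[Si](C)(C)C(C)(C)C)C[C@](C)(C(=O)OC(C)(C)C)c1cc(O)cc(CCO[Si](C)(C)C(C)(C)C)c1C | intermediate
17 | tert-butyl (1S,4aR)-1,4a-dimethyl-3,7-dioxo-5-[2-(TBSO)ethyl]-1,2,3,4,4a,7-hexahydronaphthalene-1-carboxylate (labdane 2,7-dioxo-5,8-diene; 4S,10R) | C[C@]12CC(=O)C[C@](C)(C(=O)OC(C)(C)C)C1=CC(=O)C=C2CCO[Si](C)(C)C(C)(C)C | intermediate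
18 | C2 tosylhydrazone of 17 | C[C@]12CC(=NNS(=O)(=O)c3ccc(C)cc3)C[C@](C)(C(=O)OC(C)(C)C)C1=CC(=O)C=C2CCO[Si](C)(C)C(C)(C)C | intermediate
19 | C2 N-(1,3,2-benzodioxaborol-2-yl)-N′-tosylhydrazine from 18 | C[C@]12CC(N(B3Oc4ccccc4O3)NS(=O)(=O)c3ccc(C)cc3)C[C@](C)(C(=O)OC(C)(C)C)C1=CC(=O)C=C2CCO[Si](C)(C)C(C)(C)C | intermediate
20 | tert-butyl (1S,4aR)-1,4a-dimethyl-7-oxo-5-[2-(TBSO)ethyl]-1,2,3,4,4a,7-hexahydronaphthalene-1-carboxylate | C[C@]12CCC[C@](C)(C(=O)OC(C)(C)C)C1=CC(=O)C=C2CCO[Si](C)(C)C(C)(C)C | intermediate
21 | tert-butyl (1S,4aR,5S,8aR)-1,4a-dimethyl-7-oxo-5-[2-(TBSO)ethyl]decahydronaphthalene-1-carboxylate (H5α, H9α) | C[C@]12CCC[C@](C)(C(=O)OC(C)(C)C)[C@@H]1CC(=O)C[C@@H]2CCO[Si](C)(C)C(C)(C)C | intermediate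
22 | lithium C7–C8 enolate of 21 | C[C@]12CCC[C@](C)(C(=O)OC(C)(C)C)[C@@H]1CC(O[Li])=C[C@@H]2CCO[Si](C)(C)C(C)(C)C | intermediate
23 | tert-butyl (1S,4aR,5S,6R,8aR)-6-(hydroxymethyl)-1,4a-dimethyl-7-oxo-5-[2-(TBSO)ethyl]decahydronaphthalene-1-carboxylate (C17 α, equatorial) | C[C@]12CCC[C@](C)(C(=O)OC(C)(C)C)[C@@H]1CC(=O)[C@@H](CO)[C@@H]2CCO[Si](C)(C)C(C)(C)C | intermediate
24 | tert-butyl (1S,4aR,5S,6R,8aR)-6-[(methoxymethoxy)methyl]-1,4a-dimethyl-7-oxo-5-[2-(TBSO)ethyl]decahydronaphthalene-1-carboxylate | C[C@]12CCC[C@](C)(C(=O)OC(C)(C)C)[C@@H]1CC(=O)[C@@H](COCOC)[C@@H]2CCO[Si](C)(C)C(C)(C)C | intermediate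
25 | C7 tosylhydrazone of 24 | C[C@]12CCC[C@](C)(C(=O)OC(C)(C)C)[C@@H]1CC(=NNS(=O)(=O)c3ccc(C)cc3)[C@@H](COCOC)[C@@H]2CCO[Si](C)(C)C(C)(C)C | intermediate
26 | C7 N-(1,3,2-benzodioxaborol-2-yl)-N′-tosylhydrazine from 25 | C[C@]12CCC[C@](C)(C(=O)OC(C)(C)C)[C@@H]1CC(N(B3Oc4ccccc4O3)NS(=O)(=O)c3ccc(C)cc3)[C@@H](COCOC)[C@@H]2CCO[Si](C)(C)C(C)(C)C | intermediate
27 | tert-butyl (1S,4aR,5S,6R,8aR)-6-[(methoxymethoxy)methyl]-1,4a-dimethyl-5-[2-(TBSO)ethyl]decahydronaphthalene-1-carboxylate | C[C@]12CCC[C@](C)(C(=O)OC(C)(C)C)[C@@H]1CC[C@@H](COCOC)[C@@H]2CCO[Si](C)(C)C(C)(C)C | intermediate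
28 | tert-butyl (1S,4aR,5S,6R,8aR)-5-(2-hydroxyethyl)-6-[(methoxymethoxy)methyl]-1,4a-dimethyldecahydronaphthalene-1-carboxylate | C[C@]12CCC[C@](C)(C(=O)OC(C)(C)C)[C@@H]1CC[C@@H](COCOC)[C@@H]2CCO | intermediate
29 | tert-butyl (1S,4aR,5S,6R,8aR)-5-(2-iodoethyl)-6-[(methoxymethoxy)methyl]-1,4a-dimethyldecahydronaphthalene-1-carboxylate | C[C@]12CCC[C@](C)(C(=O)OC(C)(C)C)[C@@H]1CC[C@@H](COCOC)[C@@H]2CC[I] | intermediate
30 | 3-bromo-2(5H)-furanone | O=C1OCC=C1Br | starting material
31 | alkylzinc iodide from 29 (C12–Zn–I) | C[C@]12CCC[C@](C)(C(=O)OC(C)(C)C)[C@@H]1CC[C@@H](COCOC)[C@@H]2CC[Zn]I | intermediate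
32 | tert-butyl (1S,4aR,5S,6R,8aR)-6-[(methoxymethoxy)methyl]-1,4a-dimethyl-5-[2-(2-oxo-2,5-dihydrofuran-3-yl)ethyl]decahydronaphthalene-1-carboxylate | C[C@]12CCC[C@](C)(C(=O)OC(C)(C)C)[C@@H]1CC[C@@H](COCOC)[C@@H]2CCC1=CCOC1=O | intermediate
33 | (1S,4aR,5S,6R,8aR)-6-(hydroxymethyl)-1,4a-dimethyl-5-[2-(2-oxo-2,5-dihydrofuran-3-yl)ethyl]decahydronaphthalene-1-carboxylic acid (CNP0562063.1) | C[C@]12CCC[C@](C)(C(=O)O)[C@@H]1CC[C@@H](CO)[C@@H]2CCC1=CCOC1=O | target

## Step count and least certain steps

Total: 20 steps. Longest linear sequence: 20 steps from 1; 6 and 30 are purchased and enter at steps 4 and 19.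

Step 11 (key step). Three processes may compete. Carbon–carbon bond formation at the unsubstituted ortho carbon C6, followed by rearomatisation, would give a tetralone. The enol ether may be oxidised or protodesilylated before it cyclises. The relay from C4 to C10 may be weak, because it rests only on the difference between an axial ester and an axial methyl group. The fallback inverts the polarity of the ring closure and needs no oxidant. Starting from 16, N-bromosuccinimide in THF at −78 °C should brominate the enol ether faster than the phenol and give tert-butyl (S)-5-bromo-2-{5-hydroxy-2-methyl-3-[2-(TBSO)ethyl]phenyl}-2-methyl-4-oxopentanoate F1. One equivalent of KOt-Bu in t-BuOH/THF then forms only the phenoxide, which is alkylated at its para carbon by the bromomethyl ketone (the classical phenoxide para-alkylation to a cyclohexadienone). This closes the same C1–C10 bond and rejoins the route at 17. The C10 epimers are diastereomers and can be separated at that stage.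

Step 4. Oxidative addition and reductive elimination next to the ortho methyl group may be slow, which would lead to low conversion, hydrodehalogenation or eroded enantioselectivity. The fallback builds C4 by enolate alkylation instead of arylation.
- From 5, palladium-catalysed α-arylation of tert-butyl propanoate (Pd(dba)2, P(t-Bu)3, lithium dicyclohexylamide, toluene, rt) forms only a tertiary centre and tolerates ortho substituents. It gives racemic tert-butyl 2-{5-(benzyloxy)-2-methyl-3-[2-(TBSO)ethyl]phenyl}propanoate F2.
- LDA and allyl bromide give racemic tert-butyl 2-{5-(benzyloxy)-2-methyl-3-[2-(TBSO)ethyl]phenyl}-2-methylpent-4-enoate F3.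
- Tsuji–Wacker oxidation (PdCl2, CuCl, O2, DMF/H2O) gives the racemic keto ester F4.
- Preparative chromatography on a chiral stationary phase separates 12 from its (R)-enantiomer F5.

This sequence rejoins the route at 12 and replaces steps 4–8, at the price of half the material.

Step 10. The enol silane may be lost during the carbonate-mediated unmasking of the phenol, the two O–Si bonds may not be told apart cleanly, and the enolate may attack the ester in a Dieckmann-type closure if silylation is slow. The fallback uses orthogonal silyl groups instead of a rate difference between like groups. From 13, Me3SiCl and Et3N give tert-butyl (S)-2-{2-methyl-3-[2-(TBSO)ethyl]-5-(trimethylsilyloxy)phenyl}-2-methyl-4-oxopentanoate F6. LDA and TBSOTf at −78 °C give the mixed silyl compound tert-butyl (S)-4-(TBSO)-2-{2-methyl-3-[2-(TBSO)ethyl]-5-(trimethylsilyloxy)phenyl}-2-methylpent-4-enoate F7. Brief methanolysis (K2CO3, MeOH, 0 °C) removes only the aryl trimethylsilyl group and rejoins the route at 16.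

Step 13. Hydrogen may be delivered to the β-face at C5 or C9, giving a cis-fused decalin or an axial side chain, as is known for related steroidal enones on palladium; the hindered C5=C6 bond may also reduce slowly. Neither centre can be corrected later. The fallback replaces surface-controlled addition by a dissolving-metal reduction, in which each β-carbon is protonated axially to the more stable trans arrangement. From 20, Li in NH3/THF with t-BuOH should reduce both enone units and the ketone to tert-butyl (1S,4aR,5S,8aR)-7β-hydroxy-1,4a-dimethyl-5-[2-(TBSO)ethyl]decahydronaphthalene-1-carboxylate F8. Dess–Martin oxidation returns to the route at 21.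

Step 14. Enolisation toward C6 may compete, and the aldol may add a second formaldehyde or revert on handling. The fallback makes the enolate regiospecific by keeping one double bond. From 20, hydrogenation with RhCl(PPh3)3 should saturate only the less hindered C8=C9 bond from the α-face and give the enone tert-butyl (1S,4aR,5S)-1,4a-dimethyl-7-oxo-5-[2-(TBSO)ethyl]-1,2,3,4,4a,5,6,7-octahydronaphthalene-1-carboxylate F9. In F9, C6 is vinylic and both γ-carbons are quaternary, so LDA can deprotonate only C8. Formaldehyde then gives tert-butyl (1S,4aR,5S,6R)-6-(hydroxymethyl)-1,4a-dimethyl-7-oxo-5-[2-(TBSO)ethyl]-1,2,3,4,4a,5,6,7-octahydronaphthalene-1-carboxylate F10. Hydrogenation of the remaining C5=C6 bond over Pd/C rejoins the route at 23.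

## Further compounds

F1 | step 11 | tert-butyl (S)-5-bromo-2-{5-hydroxy-2-methyl-3-[2-(TBSO)ethyl]phenyl}-2-methyl-4-oxopentanoate | BrCC(=O)C[C@](C)(C(=O)OC(C)(C)C)c1cc(O)cc(CCO[Si](C)(C)C(C)(C)C)c1C
F2 | step 4 | tert-butyl 2-{5-(benzyloxy)-2-methyl-3-[2-(TBSO)ethyl]phenyl}propanoate (racemic) | CC(C(=O)OC(C)(C)C)c1cc(OCc2ccccc2)cc(CCO[Si](C)(C)C(C)(C)C)c1C
F3 | step 4 | tert-butyl 2-{5-(benzyloxy)-2-methyl-3-[2-(TBSO)ethyl]phenyl}-2-methylpent-4-enoate (racemic) | C=CCC(C)(C(=O)OC(C)(C)C)c1cc(OCc2ccccc2)cc(CCO[Si](C)(C)C(C)(C)C)c1C
F4 | step 4 | tert-butyl 2-{5-(benzyloxy)-2-methyl-3-[2-(TBSO)ethyl]phenyl}-2-methyl-4-oxopentanoate (racemic) | CC(=O)CC(C)(C(=O)OC(C)(C)C)c1cc(OCc2ccccc2)cc(CCO[Si](C)(C)C(C)(C)C)c1C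
F5 | step 4 | tert-butyl (R)-2-{5-(benzyloxy)-2-methyl-3-[2-(TBSO)ethyl]phenyl}-2-methyl-4-oxopentanoate | CC(=O)C[C@@](C)(C(=O)OC(C)(C)C)c1cc(OCc2ccccc2)cc(CCO[Si](C)(C)C(C)(C)C)c1C
F6 | step 10 | tert-butyl (S)-2-{2-methyl-3-[2-(TBSO)ethyl]-5-(trimethylsilyloxy)phenyl}-2-methyl-4-oxopentanoate | CC(=O)C[C@](C)(C(=O)OC(C)(C)C)c1cc(O[Si](C)(C)C)cc(CCO[Si](C)(C)C(C)(C)C)c1C
F7 | step 10 | tert-butyl (S)-4-(TBSO)-2-{2-methyl-3-[2-(TBSO)ethyl]-5-(trimethylsilyloxy)phenyl}-2-methylpent-4-enoate | C=C(O[Si](C)(C)C(C)(C)C)C[C@](C)(C(=O)OC(C)(C)C)c1cc(O[Si](C)(C)C)cc(CCO[Si](C)(C)C(C)(C)C)c1C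
F8 | step 13 | tert-butyl (1S,4aR,5S,8aR)-7β-hydroxy-1,4a-dimethyl-5-[2-(TBSO)ethyl]decahydronaphthalene-1-carboxylate (equatorial alcohol) | C[C@]12CCC[C@](C)(C(=O)OC(C)(C)C)[C@@H]1C[C@H](O)C[C@@H]2CCO[Si](C)(C)C(C)(C)C
F9 | step 14 | tert-butyl (1S,4aR,5S)-1,4a-dimethyl-7-oxo-5-[2-(TBSO)ethyl]-1,2,3,4,4a,5,6,7-octahydronaphthalene-1-carboxylate | C[C@]12CCC[C@](C)(C(=O)OC(C)(C)C)C1=CC(=O)C[C@@H]2CCO[Si](C)(C)C(C)(C)C
F10 | step 14 | tert-butyl (1S,4aR,5S,6R)-6-(hydroxymethyl)-1,4a-dimethyl-7-oxo-5-[2-(TBSO)ethyl]-1,2,3,4,4a,5,6,7-octahydronaphthalene-1-carboxylate | C[C@]12CCC[C@](C)(C(=O)OC(C)(C)C)C1=CC(=O)[C@@H](CO)[C@@H]2CCO[Si](C)(C)C(C)(C)C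
A1 | alternative 1 | trans-fused octalin aldehyde with C6=C7 alkene and exocyclic C8=C17 methylene (tert-butyl ester) | C[C@]12CCC[C@](C)(C(=O)OC(C)(C)C)[C@@H]1C=CC(=C)[C@@H]2C=O
A2 | alternative 1 | acyclic (E)-enal tethered to a vinylallene through the quaternary C4 (tert-butyl ester) | O=C/C=C(C)/CCC[C@](C)(C(=O)OC(C)(C)C)/C=C/C=C=C
A3 | alternative 1 | dimethylaluminium chloride | C[Al](C)Cl
A4 | alternative 2 | ring B-fused cyclopentenone (C9=C11, C12 ketone, C17 methylene) | C[C@]12C=CC[C@](C)(C(=O)OC(C)(C)C)[C@@H]1CC[C@H]3CC(=O)C=C23
A5 | alternative 2 | tert-butyl 2-(but-3-en-1-yl)-3-ethynyl-1,3-dimethylcyclohex-4-ene-1-carboxylate configured as in A4 | C#C[C@@]1(C)C=CC[C@](C)(C(=O)OC(C)(C)C)[C@@H]1CCC=C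
A6 | alternative 2 | dicobalt octacarbonyl | [Co].[Co].[C-]#[O+].[C-]#[O+].[C-]#[O+].[C-]#[O+].[C-]#[O+].[C-]#[O+].[C-]#[O+].[C-]#[O+]
A7 | alternative 3 | ring A cyclohex-3-enecarbaldehyde with C4, C5 and C8 configured as in 33 | CC1=CCC[C@](C)(C=O)[C@@H]1CC[C@@H](CO[Si](C)(C)C(C)(C)C)C=C
A8 | alternative 3 | tert-butyl{[(2R,5E)-6-methyl-2-vinylocta-5,7-dien-1-yl]oxy}dimethylsilane | C=C/C(C)=C/CC[C@@H](CO[Si](C)(C)C(C)(C)C)C=C
A9 | alternative 3 | 2-methylacrolein | CC(=C)C=O
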